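**Strategy**

The route rests on cutting the unbranched stearoyl chain at C8–C9 (acyl numbering, C1 = ester carbonyl). This CH2–CH2 bond is read as a hydrogenated olefin. It is made by ruthenium-catalysed cross-metathesis of two terminal alkenes, 3-(3,4-dihydroxy-5-methoxyphenyl)propyl non-8-enoate and undec-1-ene, with hydrogenation of the new C8=C9 alkene in the same pot, so the operation delivers the target directly. The step exploits the fact that C8 and C9 are unfunctionalised, stereochemically silent methylenes, remote from the ester and from the free catechol ring (1-alkyl-3,4-dihydroxy-5-methoxybenzene), so no protecting group is needed. The precursor ester comes in three steps from 5-hydroxyvanillin.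

Key step: step 4

Remark: the target has no stereocentre, so the E/Z composition of the transient C8=C9 alkene is immaterial; all catechol-bearing compounds are handled under argon.

**Route**

Step 1
Reactants: 1 3,4-dihydroxy-5-methoxybenzaldehyde (5-hydroxyvanillin); 2 2,2-dimethyl-1,3-dioxane-4,6-dione (Meldrum's acid)
Product: 5 3-(3,4-dihydroxy-5-methoxyphenyl)propanoic acid, via benzylidene Meldrum's acid 3 (not isolated), via benzyl Meldrum's acid 4 (not isolated)
Conditions: HCO2H/Et3N (5:2, TEAF), 95–100 °C, Ar; then aq HCl
Reagents that add atoms: none
Why: One-pot reductive Knoevenagel sequence: the aldehyde condenses with Meldrum's acid, triethylammonium formate transfers hydride to the electrophilic benzylidene, and the alkylated Meldrum's acid loses acetone and CO2 on heating to give the 3-arylpropanoic acid, with the phenols left untouched in the weakly acidic medium.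

Step 2
Reactants: 5 3-(3,4-dihydroxy-5-methoxyphenyl)propanoic acid
Product: 6 3-(3,4-dihydroxy-5-methoxyphenyl)propan-1-ol
Conditions: LiAlH4 (excess), THF, 0 °C to reflux, Ar; then 1 M HCl
Reagents that add atoms: none
Why: LiAlH4 reduction of a carboxylic acid to the primary alcohol; the two phenols are only deprotonated (extra hydride is supplied) and should be released from aluminium on acidic work-up, and nothing else in 5 is reducible.

Step 3
Reactants: 6 3-(3,4-dihydroxy-5-methoxyphenyl)propan-1-ol; 7 non-8-enoic acid
Product: 8 3-(3,4-dihydroxy-5-methoxyphenyl)propyl non-8-enoate
Conditions: Novozym 435 (immobilised Candida antarctica lipase B), 4 Å MS, 2-methyl-2-butanol, 50–60 °C, Ar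
Reagents that add atoms: none
Why: Lipase-catalysed chemoselective esterification: the acyl-enzyme is attacked by the unhindered primary aliphatic hydroxyl but not by the phenolic hydroxyls, as in the known lipophilisation of hydroxytyrosol-type phenolic alcohols with fatty acids, and the sieves remove water to drive the equilibrium.

Step 4
Reactants: 8 3-(3,4-dihydroxy-5-methoxyphenyl)propyl non-8-enoate; 9 undec-1-ene
Product: 11 3-(3,4-dihydroxy-5-methoxyphenyl)propyl octadecanoate, via octadec-8-enoate ester 10 (not isolated)
Conditions: Hoveyda–Grubbs II (5 mol%), AcOH (10 mol%), 9 (5 equiv), toluene, 40 °C, Ar sparge; then Pd/C (10%), H2 (1 atm), EtOAc, rt, same pot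
Reagents that add atoms: none
Why: The ruthenium alkylidene exchanges the two terminal alkenes through [2+2]/retro-[2+2] metallacyclobutane steps (Chauvin mechanism), ethene is expelled and the C8=C9 bond is formed, after which Pd/C and H2 saturate it in the same flask. The closest known reaction type is cross-metathesis of two type I terminal alkenes followed by one-pot hydrogenation, as used for long-chain lipids. No ring is closed and no stereocentre is created, so the geometry of 10 does not matter. The step needs chemoselectivity for the terminal C=C over the ester and the free catechol, and cross- over homo-coupling: ruthenium carbenes tolerate neutral phenols, the catechol is remote from the alkene, and a fivefold excess of cheap 9 should channel 8 statistically into the cross product. It also needs positional fidelity of the double bonds, which acetic acid should secure by quenching ruthenium hydrides that would cause chain walking and chain-length homologues. The hydrogenation should spare the arene, the methyl ether and the ester because the molecule has no benzylic or allylic C–O bond; undecane and icosane from excess 9 are removed by chromatography.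

**Compound list**

1 | 3,4-dihydroxy-5-methoxybenzaldehyde (5-hydroxyvanillin) | O=Cc1cc(O)c(O)c(OC)c1 | starting material
2 | 2,2-dimethyl-1,3-dioxane-4,6-dione (Meldrum's acid) | CC1(C)OC(=O)CC(=O)O1 | starting material
3 | 5-(3,4-dihydroxy-5-methoxybenzylidene)-2,2-dimethyl-1,3-dioxane-4,6-dione | CC1(C)OC(=O)C(=Cc2cc(O)c(O)c(OC)c2)C(=O)O1 | intermediate
4 | 5-(3,4-dihydroxy-5-methoxybenzyl)-2,2-dimethyl-1,3-dioxane-4,6-dione | CC1(C)OC(=O)C(Cc2cc(O)c(O)c(OC)c2)C(=O)O1 | intermediate
5 | 3-(3,4-dihydroxy-5-methoxyphenyl)propanoic acid | OC(=O)CCc1cc(O)c(O)c(OC)c1 | intermediate
6 | 3-(3,4-dihydroxy-5-methoxyphenyl)propan-1-ol | OCCCc1cc(O)c(O)c(OC)c1 | intermediate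
7 | non-8-enoic acid | C=CCCCCCCC(=O)O | starting material
8 | 3-(3,4-dihydroxy-5-methoxyphenyl)propyl non-8-enoate | C=CCCCCCCC(=O)OCCCc1cc(O)c(O)c(OC)c1 | intermediate
9 | undec-1-ene | C=CCCCCCCCCC | starting material
10 | 3-(3,4-dihydroxy-5-methoxyphenyl)propyl (E)-octadec-8-enoate (E isomer drawn; an E/Z mixture is expected) | CCCCCCCCC/C=C/CCCCCCC(=O)OCCCc1cc(O)c(O)c(OC)c1 | intermediate
11 | 3-(3,4-dihydroxy-5-methoxyphenyl)propyl octadecanoate | CCCCCCCCCCCCCCCCCC(=O)OCCCc1cc(O)c(O)c(OC)c1 | target

**Summary**

Total step count: 4.
Longest linear sequence: 4 steps (1 → 5 → 6 → 8 → 11).

**Steps most likely to fail**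

1. Step 4 (key step). The free catechol may deactivate the ruthenium carbene. Alternatively, ruthenium hydride may move the terminal double bonds along the chains before metathesis, so that chain-length homologues form that cannot be separated after hydrogenation. Fallback: the C8–C9 bond is made before the catechol is present and without any alkene, by copper-catalysed sp3–sp3 Grignard coupling. Commercial 8-bromooctanoic acid (OC(=O)CCCCCCCBr) is deprotonated in THF at −20 °C by the first equivalent of commercial decylmagnesium bromide (CCCCCCCCCC[Mg]Br) to give bromomagnesium 8-bromooctanoate F1. A second equivalent then displaces the primary bromide under Li2CuCl4 catalysis (THF, −20 to 0 °C; aq HCl work-up) to give octadecanoic acid F2. F2 is esterified with alcohol 6 under the lipase conditions of step 3 (Novozym 435, 4 Å MS, 2-methyl-2-butanol, 60 °C). This fallback sets out from 6 and comes back to the route at 11.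

2. Step 1. Conjugate transfer reduction of the electron-rich benzylidene intermediate may stall, or Meldrum's acid may decompose thermally before it condenses with the deactivated aldehyde. Fallback: Knoevenagel–Doebner condensation of 1 with malonic acid (pyridine, cat. piperidine, 90 °C) should give (E)-3-(3,4-dihydroxy-5-methoxyphenyl)prop-2-enoic acid F3 (5-hydroxyferulic acid). Its double bond is then hydrogenated (H2, Pd/C, MeOH, rt). This fallback sets out from 1 and comes back at 5.

3. Step 3. Acyl transfer may be slow or incomplete because the polar triol dissolves poorly in media the lipase tolerates, and the catechol may oxidise in air over the long reaction time. Fallback: chemoselective Mitsunobu esterification of 6 with 7 (PPh3, DIAD, THF, 0 °C to rt). The alcohol is activated as its alkoxyphosphonium ion and only the carboxylic acid is acidic enough to act as the nucleophile, so the phenols should stay free. This fallback sets out from 6 and comes back at 8, and it makes no new compound (F0).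

**Further compounds**

F1 | step 4 | bromomagnesium 8-bromooctanoate | [O-]C(=O)CCCCCCCBr.[Mg+2].[Br-]
F2 | step 4 | octadecanoic acid | CCCCCCCCCCCCCCCCCC(=O)O
F3 | step 1 | (E)-3-(3,4-dihydroxy-5-methoxyphenyl)prop-2-enoic acid | OC(=O)/C=C/c1cc(O)c(O)c(OC)c1
F0 | step 3 | none | none
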